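## Analysis of the target

Compound 29 is a flavan-3-ol: a benzene ring (ring A) fused to a dihydropyran (ring C), with the catechol-derived ring B on C2 and a hydroxyl on C3. The two stereocentres are adjacent, C2 (R) and C3 (S), and trans on ring C. In the open chain C1'–C2–C3–C4 this is the 1,2-anti arrangement of O1 and O3. Ring A is a phloroglucinol unit whose three oxygens end up different: O1 is the ring ether, O5 carries a galloyl ester and O7 is a free phenol. On ring B, O4' is acylated and the neighbouring O3' is free. The sensitive points are the two aryl esters (solvolysis, and 4'-O to 3'-O migration once the catechol is unmasked), the benzylic C2–O1 bond para to an oxygenated ring (ionisation, epimerisation, hydrogenolysis), and the air-sensitive catechol and pyrogallol units. The skeleton is simple; the difficulty is placing two identical acyl groups on exactly two of nine hydroxyls, above all telling O5 from O7. The plan rests on the two bonds that fuse ring A to ring C, C8a–O1 and C4a–C4. The chain O1–C2–C3–C4 can therefore tether a pyridazine carbon (future C8a) to an alkyne (future C4a and C5), and a boron atom on the alkyne terminus then marks C5 alone.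

## Retrosynthetic reasoning

**29 from 28.** Every hydroxyl that must end free (3-OH, 7-OH, 3'-OH and the six galloyl phenols) is cut back to a benzyl ether. One neutral hydrogenolysis then ends the synthesis, and the two aryl esters never meet base or nucleophile.

**28 from 26 and 27.** The two ester C–O bonds are cut. Diol 26 has only two free hydroxyls, the phenols at C5 and C4', so the double acylation with acid 27 needs no selectivity.

**26 from 25 from 24.** The 4'-OH comes from a methoxymethyl ether, cleaved by acid and orthogonal to benzyl. The 5-OH is traced back to a C5–B bond. The oxygen that is hardest to tell from O7 is thus not an oxygen until late in the route.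

**24 from 22 (key disconnection).** The bonds C4a–C8a and C5–C6 are cut and two nitrogen atoms are placed between C8a and C6. Ring A becomes a 3-alkoxy-5-benzyloxypyridazine, C4a and C5 become an alkynylboronate, and O1–C2–C3–C4 becomes the tether. This cut is chosen because one thermal operation closes rings A and C, delivers the arene at the right oxidation level, and fixes the positions of O1, O7 and boron by connectivity. The forward reaction must be a [4+2] addition across the diazine followed by loss of nitrogen, without touching C2 or C3.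

**22 from 19 from 18.** The C–B bond is cut to the terminal alkyne C–H, and that to a C–Si bond. The silyl cap is needed earlier, where a free alkyne would interfere with the Grignard and alkoxide steps.

**18 from 14 and 16; 16 from 15.** The aryl ether bond O1–C8a is cut. It forms by substitution at the diazine carbon, so C2 is a spectator. The order of the two substitutions on dichloride 15 decides which oxygen is benzylated (future O7) and which becomes O1.

**14 from 13.** The C2–H bond is cut. A chelation-controlled hydride delivery must relay the configuration of C3 to C2 and give the anti alcohol.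

**13 from 8 and 11 (through 12).** The bond C2–C1' is cut. Ring B enters as an aryl nucleophile on an amide that stops at the ketone stage.

**8 from 7 from 4 and 5; 4 from 1 and 2.** The bond C3–C4 is cut. An auxiliary-controlled alkylation of a glycolate sets C3 and brings in the three carbons C4, C4a and C5.

**11 from 10 from 9.** Bromination para to the free hydroxyl of 9 fixes that the oxygen para to C1' (future O4') carries the acid-labile group and O3' the benzyl group.

## Alternatives that were turned down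

**Alternative 1: asymmetric epoxidation of a chalcone.**
- Disconnection: O1–C2 and the C3–O bond are traced to the epoxide A2, and that to the C2=C3 double bond of chalcone A1 (C4 is the ketone carbon).
- Forward key step: a peptide-catalysed nucleophilic epoxidation of the Juliá–Colonna type converts A1 into A2 and sets both stereocentres in one catalytic step.
- For it: cheap aldol chemistry and a catalytic stereo-step. The symmetric ring A also solves the O5/O7 problem, since one of the two equivalent ortho oxygens becomes O1 and the other O5.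
- Against it: the doubly ortho-substituted aryl ketone is twisted out of conjugation, which is unfavourable for this epoxidation, so the enantioselectivity is uncertain. After the key step, exactly one of two equivalent acetal groups must be removed to close ring C at the benzylic epoxide carbon. The C4 carbonyl then has to be removed in two redox steps at an ionisable benzylic position. The new 3-OH must also be masked before the gallates go on.
- Comparison: this route is stronger on thermal mildness and on the precedent of its ring closure. The chosen route never needs redox adjustment at C4, sets its stereocentres by two well-understood controls, and leaves no functional-group repair after the key step.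

**Alternative 2: Danheiser benzannulation.**
- Disconnection: ring A is cut at C4a–C5 and C8–C8a (and C5–C6) into cyclobutenone A3 and siloxyalkyne A4.
- Forward key step: heating A3 with A4 triggers the ring-opening, [2+2], ring-opening, electrocyclisation cascade. It gives resorcinol A5 with a free 5-OH, O1 as a silyl ether and O7 as a benzyl ether.
- For it: all three ring-A oxygens are told apart in one step at moderate temperature. This is equal to the chosen plan on that point, and better on thermal demand.
- Against it: ring C is still open. The O1–C2 bond must be made by substitution with inversion at an electron-rich benzylic carbon of the syn-diol, where ionisation erodes stereochemistry. The free 5-OH appears early and must be carried or masked. Both A3 and A4 need several steps and are hydrolytically fragile.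
- Comparison: the chosen plan makes O1–C2 at oxygen before the key step and closes both rings at once, at the price of a hotter key step.

**Alternative 3: quinone methide hetero-Diels–Alder.**
- Disconnection: ring C is cut at C3–C4 and O1–C2 into salicyl alcohol A6 and styrylboronate A7.
- Forward key step: a chiral Brønsted acid generates the ortho-quinone methide from A6. It adds across A7 to give the trans chroman A8, whose C3–B bond is later oxidised with retention.
- For it: it is the most convergent plan. It joins both aryl fragments, closes ring C and sets both stereocentres in one step; it is clearly stronger on step count.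
- Against it: an alkenylboronate is a weak partner for an inverse-demand heterodiene. The phloroglucinol-type quinone methide is stabilised and sluggish. Absolute control by the acid is unproven for this pairing. The acid must also coexist with two acetal protecting groups, and A6 needs its own ring-A differentiation.
- Comparison: the chosen plan draws its stereocontrol from an auxiliary and a chelate, both predictable, and confines the uncertainty to reactivity rather than to selectivity.

Key step: step 12

Assumption: compounds 1, 2, 5, 9, 15 and 27 are taken as purchasable; the galloyl unit is bought as its tribenzyl ether acid 27 rather than built from gallic acid.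

## Route

Step 1
Reactants: 1 (R)-4-benzyloxazolidin-2-one; 2 benzyloxyacetyl chloride
Product: 4 (R)-4-benzyl-3-[2-(benzyloxy)acetyl]oxazolidin-2-one, via N-lithio oxazolidinone 3 (not isolated)
Conditions: n-BuLi, THF, −78 °C; then 2, −78 → 0 °C
Reagents that add atoms: none
Why: N-acylation of the lithiated oxazolidinone by an acid chloride (standard imide formation); no stereocentre is formed or touched.

Step 2
Reactants: 4 (R)-4-benzyl-3-[2-(benzyloxy)acetyl]oxazolidin-2-one; 5 (3-bromoprop-1-yn-1-yl)triisopropylsilane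
Product: 7 (R)-4-benzyl-3-[(S)-2-(benzyloxy)-5-(triisopropylsilyl)pent-4-ynoyl]oxazolidin-2-one, via sodium Z-enolate 6 (not isolated)
Conditions: NaN(SiMe3)2, THF, −78 °C; then 5, −78 → −45 °C
Reagents that add atoms: none
Why: Evans asymmetric alkylation of a glycolate imide: the chelated Z-enolate 6 is alkylated on the face away from the C4 benzyl group, which with the (R)-auxiliary should give the (S) α-benzyloxy centre (future C3); the silyl cap removes the acidic alkyne proton.

Step 3
Reactants: 7 (R)-4-benzyl-3-[(S)-2-(benzyloxy)-5-(triisopropylsilyl)pent-4-ynoyl]oxazolidin-2-one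
Product: 8 (S)-2-(benzyloxy)-N-methoxy-N-methyl-5-(triisopropylsilyl)pent-4-ynamide
Conditions: MeNHOMe·HCl, AlMe3, CH2Cl2, −10 → 0 °C
Reagents that add atoms: N,O-dimethylhydroxylamine hydrochloride, CNOC.Cl
Why: Aluminium-amide aminolysis of the exocyclic imide carbonyl (Weinreb amide formation) releases the auxiliary under conditions that do not enolise the α-alkoxy centre.

Step 4
Reactants: 9 2-(benzyloxy)phenol
Product: 10 2-(benzyloxy)-4-bromophenol
Conditions: NBS, MeCN, 0 °C
Reagents that add atoms: N-bromosuccinimide, O=C1CCC(=O)N1Br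
Why: Electrophilic aromatic bromination is directed para to the free hydroxyl, the stronger donor, so bromine should enter at the carbon that becomes C1'.

Step 5
Reactants: 10 2-(benzyloxy)-4-bromophenol
Product: 11 2-(benzyloxy)-4-bromo-1-(methoxymethoxy)benzene
Conditions: MOMCl, i-Pr2NEt, CH2Cl2, 0 °C → rt
Reagents that add atoms: chloromethyl methyl ether, COCCl
Why: O-alkylation of the phenol to the methoxymethyl acetal; this group is orthogonal to benzyl and tolerates Grignard, hydride, alkoxide and amide-base steps.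

Step 6
Reactants: 11 2-(benzyloxy)-4-bromo-1-(methoxymethoxy)benzene; 8 (S)-2-(benzyloxy)-N-methoxy-N-methyl-5-(triisopropylsilyl)pent-4-ynamide
Product: 13 (S)-2-(benzyloxy)-1-[3-(benzyloxy)-4-(methoxymethoxy)phenyl]-5-(triisopropylsilyl)pent-4-yn-1-one, via arylmagnesium bromide 12 (not isolated)
Conditions: Mg, BrCH2CH2Br (cat.), THF, 45 °C; then 8, THF, 0 °C; aq. NH4Cl
Reagents that add atoms: none
Why: Grignard addition to a Weinreb amide stops at the ketone because the magnesium chelate collapses only on work-up; the capped alkyne is inert and the α-centre is not enolised before the quench.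

Step 7
Reactants: 13 (S)-2-(benzyloxy)-1-[3-(benzyloxy)-4-(methoxymethoxy)phenyl]-5-(triisopropylsilyl)pent-4-yn-1-one
Product: 14 (1R,2S)-2-(benzyloxy)-1-[3-(benzyloxy)-4-(methoxymethoxy)phenyl]-5-(triisopropylsilyl)pent-4-yn-1-ol
Conditions: Zn(BH4)2, Et2O, −30 → 0 °C
Reagents that add atoms: none
Why: Cram-chelate reduction: the zinc of Zn(BH4)2 bridges the ketone and α-benzyloxy oxygens and hydride enters from the face bearing the α-hydrogen, which should give the 1,2-anti (1R,2S) alcohol that maps onto trans C2/C3.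

Step 8
Reactants: 15 3,5-dichloropyridazine
Product: 16 5-(benzyloxy)-3-chloropyridazine
Conditions: BnOH, NaH, THF, 0 °C → rt
Reagents that add atoms: benzyl alcohol, OCc1ccccc1
Why: SNAr on the dichlorodiazine goes first at C5, the position para to a ring nitrogen, so one equivalent of benzyloxide should leave the C3 chloride for the next substitution.

Step 9
Reactants: 14 (1R,2S)-2-(benzyloxy)-1-[3-(benzyloxy)-4-(methoxymethoxy)phenyl]-5-(triisopropylsilyl)pent-4-yn-1-ol; 16 5-(benzyloxy)-3-chloropyridazine
Product: 18 5-(benzyloxy)-3-{[(1R,2S)-2-(benzyloxy)-1-[3-(benzyloxy)-4-(methoxymethoxy)phenyl]-5-(triisopropylsilyl)pent-4-yn-1-yl]oxy}pyridazine, via sodium alkoxide 17 (not isolated)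
Conditions: NaH, THF/DMF, 0 °C; then 16, rt → 50 °C
Reagents that add atoms: none
Why: SNAr (addition–elimination) of the secondary alkoxide at the chloride-bearing carbon next to ring nitrogen; the new bond is made at oxygen, so C2 keeps its configuration, and the triisopropylsilyl alkyne resists alkoxide.

Step 10
Reactants: 18 5-(benzyloxy)-3-{[(1R,2S)-2-(benzyloxy)-1-[3-(benzyloxy)-4-(methoxymethoxy)phenyl]-5-(triisopropylsilyl)pent-4-yn-1-yl]oxy}pyridazine
Product: 19 5-(benzyloxy)-3-{[(1R,2S)-2-(benzyloxy)-1-[3-(benzyloxy)-4-(methoxymethoxy)phenyl]pent-4-yn-1-yl]oxy}pyridazine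
Conditions: Bu4NF, THF, 0 °C → rt
Reagents that add atoms: none
Why: Fluoride-induced protodesilylation of an alkynylsilane; the benzyl, acetal and heteroaryl ethers are inert to fluoride.

Step 11
Reactants: 19 5-(benzyloxy)-3-{[(1R,2S)-2-(benzyloxy)-1-[3-(benzyloxy)-4-(methoxymethoxy)phenyl]pent-4-yn-1-yl]oxy}pyridazine
Product: 22 5-(benzyloxy)-3-{[(1R,2S)-2-(benzyloxy)-1-[3-(benzyloxy)-4-(methoxymethoxy)phenyl]-5-(4,4,5,5-tetramethyl-1,3,2-dioxaborolan-2-yl)pent-4-yn-1-yl]oxy}pyridazine, via lithium acetylide 20 (not isolated), via lithium alkynyl(isopropoxy)borate 21 (not isolated)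
Conditions: LiN(i-Pr)2 (1.05 equiv), THF, −78 °C; i-PrOBpin, −78 °C; HCl (Et2O, 1.0 equiv), −78 °C → rt; filtration, used crude
Reagents that add atoms: 2-isopropoxy-4,4,5,5-tetramethyl-1,3,2-dioxaborolane, CC(C)OB1OC(C)(C)C(C)(C)O1
Why: Standard alkynylboronate preparation (acetylide, borate ester, acid collapse of the ate complex); a hindered amide base is used in place of an alkyllithium so that the acidic alkyne C–H is removed without nucleophilic addition to the diazine.

Step 12
Reactants: 22 5-(benzyloxy)-3-{[(1R,2S)-2-(benzyloxy)-1-[3-(benzyloxy)-4-(methoxymethoxy)phenyl]-5-(4,4,5,5-tetramethyl-1,3,2-dioxaborolan-2-yl)pent-4-yn-1-yl]oxy}pyridazine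
Product: 24 2-{(2R,3S)-3,7-bis(benzyloxy)-2-[3-(benzyloxy)-4-(methoxymethoxy)phenyl]chroman-5-yl}-4,4,5,5-tetramethyl-1,3,2-dioxaborolane, via bridged azo cycloadduct 23 (not isolated)
Conditions: o-C6H4Cl2 (0.01 M, degassed), 2,6-di-tert-butyl-4-methylpyridine (0.1 equiv), 180–210 °C, sealed tube
Reagents that add atoms: none
Why: The diazine acts as a 4π component through C3 and C6 and the tethered alkynylboronate as the 2π component in an intramolecular inverse-electron-demand Diels–Alder reaction, giving the 2,3-diazabicyclo[2.2.2]octatriene 23, which loses nitrogen by retro-[4+2] and aromatises. The closest known reaction type is the thermal cycloaddition–cycloreversion of 3-(alkynyloxy)-1,2-diazines to fused benzenes, together with cycloadditions of alkynylboronic esters with azadienes. Ring C closes by C4a–C8a bond formation as the six-membered ring of a type 1 intramolecular cycloaddition with the four-atom tether O1–C2–C3–C4. Ring A arises from the four diazine carbons and the two alkyne carbons when the C5–C6 bond forms and the N=N bridge is expelled. No stereocentre remains from this step, because both bridgehead epimers of 23 converge on the same arene and C2 and C3 are not involved in any bond change. The step needs regiocontrol, which the tether secures because only the C4a–C8a/C5–C6 pairing is geometrically possible, so boron must end at C5. It also needs cycloaddition to outrun heterolysis of the benzylic C2–O bond; the non-polar medium, the hindered base as acid scavenger and high dilution are chosen for that. The anti aryl and benzyloxy substituents on the tether can both lie pseudo-equatorial in the folded transition state, which should favour the reactive rotamer over the unsubstituted case.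

Step 13
Reactants: 24 2-{(2R,3S)-3,7-bis(benzyloxy)-2-[3-(benzyloxy)-4-(methoxymethoxy)phenyl]chroman-5-yl}-4,4,5,5-tetramethyl-1,3,2-dioxaborolane
Product: 25 (2R,3S)-3,7-bis(benzyloxy)-2-[3-(benzyloxy)-4-(methoxymethoxy)phenyl]chroman-5-ol
Conditions: NaBO3·4H2O, THF/H2O, rt
Reagents that add atoms: NaBO3·4H2O (sodium perborate), [Na+].[Na+].O[B-]1(O)OO[B-](O)(O)OO1
Why: ipso-Oxidation of an arylboronic ester (peroxide addition to boron, 1,2-aryl shift to oxygen, hydrolysis); the mild, non-acidic conditions leave benzyl and acetal ethers alone.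

Step 14
Reactants: 25 (2R,3S)-3,7-bis(benzyloxy)-2-[3-(benzyloxy)-4-(methoxymethoxy)phenyl]chroman-5-ol
Product: 26 (2R,3S)-3,7-bis(benzyloxy)-2-[3-(benzyloxy)-4-hydroxyphenyl]chroman-5-ol
Conditions: HCl (cat.), MeOH/THF, 40 °C
Reagents that add atoms: none
Why: Acid-catalysed acetal cleavage in which methanol traps the methoxymethyl cation, keeping it from the electron-rich ring A; benzyl ethers are stable and the mild treatment should spare the C2–O1 bond.

Step 15
Reactants: 26 (2R,3S)-3,7-bis(benzyloxy)-2-[3-(benzyloxy)-4-hydroxyphenyl]chroman-5-ol; 27 3,4,5-tris(benzyloxy)benzoic acid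
Product: 28 (2R,3S)-3,7-bis(benzyloxy)-2-{3-(benzyloxy)-4-[3,4,5-tris(benzyloxy)benzoyloxy]phenyl}chroman-5-yl 3,4,5-tris(benzyloxy)benzoate
Conditions: 27 (2.5 equiv), EDC·HCl, DMAP, CH2Cl2, rt
Reagents that add atoms: none
Why: Steglich esterification; the two phenols are the only free hydroxyls (O3 is benzylated), so both are acylated and no selectivity is required.

Step 16
Reactants: 28 (2R,3S)-3,7-bis(benzyloxy)-2-{3-(benzyloxy)-4-[3,4,5-tris(benzyloxy)benzoyloxy]phenyl}chroman-5-yl 3,4,5-tris(benzyloxy)benzoate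
Product: 29 catechin 5,4'-di-O-gallate, (2R,3S)-3,7-dihydroxy-2-[3-hydroxy-4-(3,4,5-trihydroxybenzoyloxy)phenyl]chroman-5-yl 3,4,5-trihydroxybenzoate
Conditions: H2 (1 atm), Pd(OH)2/C, THF/EtOAc, rt; filtration under argon
Reagents that add atoms: none
Why: Heterogeneous hydrogenolysis of nine O-benzyl groups; a neutral, base-free and alcohol-free medium is chosen so that the aryl esters are neither solvolysed nor shifted from O4' to O3'.

## Compound list

1 | (R)-4-benzyloxazolidin-2-one | O=C1OC[C@@H](Cc2ccccc2)N1 | starting material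
2 | benzyloxyacetyl chloride | O=C(Cl)COCc1ccccc1 | starting material
3 | lithium salt of (R)-4-benzyloxazolidin-2-one (N-lithio) | O=C1OC[C@@H](Cc2ccccc2)N1[Li] | intermediate (not isolated)
4 | (R)-4-benzyl-3-[2-(benzyloxy)acetyl]oxazolidin-2-one | O=C1OC[C@@H](Cc2ccccc2)N1C(=O)COCc1ccccc1 | intermediate
5 | (3-bromoprop-1-yn-1-yl)triisopropylsilane | BrCC#C[Si](C(C)C)(C(C)C)C(C)C | starting material
6 | sodium (Z)-enolate of 4 | O=C1OC[C@@H](Cc2ccccc2)N1/C(O[Na])=C/OCc1ccccc1 | intermediate (not isolated)
7 | (R)-4-benzyl-3-[(S)-2-(benzyloxy)-5-(triisopropylsilyl)pent-4-ynoyl]oxazolidin-2-one | O=C1OC[C@@H](Cc2ccccc2)N1C(=O)[C@@H](OCc1ccccc1)CC#C[Si](C(C)C)(C(C)C)C(C)C | intermediate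
8 | (S)-2-(benzyloxy)-N-methoxy-N-methyl-5-(triisopropylsilyl)pent-4-ynamide | CON(C)C(=O)[C@@H](OCc1ccccc1)CC#C[Si](C(C)C)(C(C)C)C(C)C | intermediate
9 | 2-(benzyloxy)phenol | Oc1ccccc1OCc1ccccc1 | starting material
10 | 2-(benzyloxy)-4-bromophenol | Oc1ccc(Br)cc1OCc1ccccc1 | intermediate
11 | 2-(benzyloxy)-4-bromo-1-(methoxymethoxy)benzene | COCOc1ccc(Br)cc1OCc1ccccc1 | intermediate
12 | [3-(benzyloxy)-4-(methoxymethoxy)phenyl]magnesium bromide | COCOc1ccc([Mg]Br)cc1OCc1ccccc1 | intermediate (not isolated)
13 | (S)-2-(benzyloxy)-1-[3-(benzyloxy)-4-(methoxymethoxy)phenyl]-5-(triisopropylsilyl)pent-4-yn-1-one | COCOc1ccc(C(=O)[C@@H](OCc2ccccc2)CC#C[Si](C(C)C)(C(C)C)C(C)C)cc1OCc1ccccc1 | intermediate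
14 | (1R,2S)-2-(benzyloxy)-1-[3-(benzyloxy)-4-(methoxymethoxy)phenyl]-5-(triisopropylsilyl)pent-4-yn-1-ol | COCOc1ccc([C@H]([C@@H](OCc2ccccc2)CC#C[Si](C(C)C)(C(C)C)C(C)C)O)cc1OCc1ccccc1 | intermediate
15 | 3,5-dichloropyridazine | Clc1cc(Cl)cnn1 | starting material
16 | 5-(benzyloxy)-3-chloropyridazine | Clc1cc(OCc2ccccc2)cnn1 | intermediate
17 | sodium alkoxide of 14 | COCOc1ccc([C@H]([C@@H](OCc2ccccc2)CC#C[Si](C(C)C)(C(C)C)C(C)C)O[Na])cc1OCc1ccccc1 | intermediate (not isolated)
18 | 5-(benzyloxy)-3-{[(1R,2S)-2-(benzyloxy)-1-[3-(benzyloxy)-4-(methoxymethoxy)phenyl]-5-(triisopropylsilyl)pent-4-yn-1-yl]oxy}pyridazine | COCOc1ccc([C@H]([C@@H](OCc2ccccc2)CC#C[Si](C(C)C)(C(C)C)C(C)C)Oc2cc(OCc3ccccc3)cnn2)cc1OCc1ccccc1 | intermediate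
19 | 5-(benzyloxy)-3-{[(1R,2S)-2-(benzyloxy)-1-[3-(benzyloxy)-4-(methoxymethoxy)phenyl]pent-4-yn-1-yl]oxy}pyridazine | COCOc1ccc([C@H]([C@@H](OCc2ccccc2)CC#C)Oc2cc(OCc3ccccc3)cnn2)cc1OCc1ccccc1 | intermediate
20 | lithium acetylide of 19 | COCOc1ccc([C@H]([C@@H](OCc2ccccc2)CC#C[Li])Oc2cc(OCc3ccccc3)cnn2)cc1OCc1ccccc1 | intermediate (not isolated)
21 | lithium alkynyl(isopropoxy)(pinacolato)borate from 20 | COCOc1ccc([C@H]([C@@H](OCc2ccccc2)CC#C[B-]2(OC(C)C)OC(C)(C)C(C)(C)O2)Oc2cc(OCc3ccccc3)cnn2)cc1OCc1ccccc1.[Li+] | intermediate (not isolated)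
22 | 5-(benzyloxy)-3-{[(1R,2S)-2-(benzyloxy)-1-[3-(benzyloxy)-4-(methoxymethoxy)phenyl]-5-(4,4,5,5-tetramethyl-1,3,2-dioxaborolan-2-yl)pent-4-yn-1-yl]oxy}pyridazine | COCOc1ccc([C@H]([C@@H](OCc2ccccc2)CC#CB2OC(C)(C)C(C)(C)O2)Oc2cc(OCc3ccccc3)cnn2)cc1OCc1ccccc1 | intermediate
23 | bridged azo cycloadduct (2,3-diazabicyclo[2.2.2]octa-2,5,7-triene fused to the new pyran ring; either bridgehead configuration) | COCOc1ccc([C@H]2OC34N=NC(C(OCc5ccccc5)=C3)C(B5OC(C)(C)C(C)(C)O5)=C4C[C@@H]2OCc2ccccc2)cc1OCc1ccccc1 | intermediate (not isolated)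
24 | 2-{(2R,3S)-3,7-bis(benzyloxy)-2-[3-(benzyloxy)-4-(methoxymethoxy)phenyl]chroman-5-yl}-4,4,5,5-tetramethyl-1,3,2-dioxaborolane | COCOc1ccc([C@H]2Oc3cc(OCc4ccccc4)cc(B4OC(C)(C)C(C)(C)O4)c3C[C@@H]2OCc2ccccc2)cc1OCc1ccccc1 | intermediate
25 | (2R,3S)-3,7-bis(benzyloxy)-2-[3-(benzyloxy)-4-(methoxymethoxy)phenyl]chroman-5-ol | COCOc1ccc([C@H]2Oc3cc(OCc4ccccc4)cc(O)c3C[C@@H]2OCc2ccccc2)cc1OCc1ccccc1 | intermediate
26 | (2R,3S)-3,7-bis(benzyloxy)-2-[3-(benzyloxy)-4-hydroxyphenyl]chroman-5-ol | Oc1ccc([C@H]2Oc3cc(OCc4ccccc4)cc(O)c3C[C@@H]2OCc2ccccc2)cc1OCc1ccccc1 | intermediate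
27 | 3,4,5-tris(benzyloxy)benzoic acid | O=C(O)c1cc(OCc2ccccc2)c(OCc2ccccc2)c(OCc2ccccc2)c1 | starting material
28 | (2R,3S)-3,7-bis(benzyloxy)-2-{3-(benzyloxy)-4-[3,4,5-tris(benzyloxy)benzoyloxy]phenyl}chroman-5-yl 3,4,5-tris(benzyloxy)benzoate | O=C(Oc1ccc([C@H]2Oc3cc(OCc4ccccc4)cc(OC(=O)c4cc(OCc5ccccc5)c(OCc5ccccc5)c(OCc5ccccc5)c4)c3C[C@@H]2OCc2ccccc2)cc1OCc1ccccc1)c1cc(OCc2ccccc2)c(OCc2ccccc2)c(OCc2ccccc2)c1 | intermediate
29 | catechin 5,4'-di-O-gallate | O=C(Oc1ccc([C@H]2Oc3cc(O)cc(OC(=O)c4cc(O)c(O)c(O)c4)c3C[C@@H]2O)cc1O)c1cc(O)c(O)c(O)c1 | target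

## Step count and least certain steps

Total step count: 16. Longest linear sequence: 13 steps (1, 2, 3, 6, 7, 9, 10, 11, 12, 13, 14, 15, 16).

**Step 12 (key step).** The cycloaddition may be too slow below the temperature at which the C2–O bond to the diazine breaks. The six-membered tether and the 5-benzyloxy donor both raise the barrier, while the para-oxygenated ring B makes heterolysis at C2 easy. That heterolysis would lead to elimination, oxygen-to-nitrogen migration or loss of configuration at C2. Protodeboronation at trace acid is a lesser risk.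

Fallback: keep the cycloaddition but remove the para donor, carrying C4' as bromine and making both acylated oxygens from boron. It sets out from amide 8 and returns at diol 26.
- Iodine–magnesium exchange on 2-(benzyloxy)-1-bromo-4-iodobenzene F1 (i-PrMgCl·LiCl, THF, −20 °C) and addition to 8 should give (S)-2-(benzyloxy)-1-[3-(benzyloxy)-4-bromophenyl]-5-(triisopropylsilyl)pent-4-yn-1-one F2.
- Zn(BH4)2 reduction as in step 7 gives the anti alcohol F3.
- Substitution on 16 as in step 9 gives the pyridazinyl ether F4.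
- Bu4NF gives the terminal alkyne F5.
- Borylation as in step 11 gives the alkynylboronate F6.
- Heating F6, now tolerable to about 250 °C because the bromo-substituted benzylic position ionises far less readily, gives the 4'-bromo chroman boronate F7.
- Miyaura borylation (B2pin2, PdCl2(dppf), KOAc, dioxane, 85 °C) gives the bis(boronate) F8.
- NaBO3·4H2O oxidises both C–B bonds of F8 to give 26, so the acetal step is no longer needed.

**Step 9.** Substitution at the deactivated C3 chloride by a hindered secondary alkoxide may be slow. Exchange of the benzyloxy group at C5 or base-induced decomposition of the alkoxide could then compete.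

Fallback: use a more electrophilic partner, from 16, returning at 18. NaSMe in THF converts 16 into 5-(benzyloxy)-3-(methylsulfanyl)pyridazine F9. Oxidation with KHSO5 (Oxone) in MeOH/H2O gives 5-(benzyloxy)-3-(methylsulfonyl)pyridazine F10. Alkoxide 17 should displace the sulfinate from F10 at 0 °C to give 18.

**Step 11.** The amide base may metalate the diazine ring, or the alkynylboronate may lose boron by hydrolysis during isolation.

Fallback: a base-free catalytic C–H borylation that gives a masked, chromatography-stable boron group, from 19, returning at 26.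
- Zn(OTf)2 (cat.), pyridine and 2,3-dihydro-1H-naphtho[1,8-de][1,3,2]diazaborinine in EtCN at 100 °C should give the alkynyl diaminonaphthalene-borane F11.
- Heating as in step 12 gives the chroman-5-yl diaminonaphthalene-borane F12.
- Aqueous HCl in THF removes the diaminonaphthalene and the methoxymethyl group together to give the boronic acid F13.
- NaBO3·4H2O oxidises F13 to 26.

**Step 2.** The sodium glycolate enolate may decompose faster than it is alkylated by the bulky propargylic bromide. Warming to force conversion would cost facial selectivity.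

Fallback: take C3 from the chiral pool, returning at 8. Methyl (S)-oxirane-2-carboxylate F14 is opened at C3 by LiC≡CSi(i-Pr)3 with BF3·OEt2 (THF, −78 °C) to give methyl (S)-2-hydroxy-5-(triisopropylsilyl)pent-4-ynoate F15. Acid-catalysed O-benzylation (benzyl trichloroacetimidate, TfOH cat.) gives methyl (S)-2-(benzyloxy)-5-(triisopropylsilyl)pent-4-ynoate F16. MeNHOMe·HCl with i-PrMgCl (THF, −20 °C) converts F16 into 8.

**Step 16.** Once the 3'-phenol is unmasked, the neighbouring galloyl group may migrate from O4' to O3'. Solvolysis of the aryl esters and hydrogenolysis of the benzylic C2–O1 bond are further risks.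

Fallback: non-reductive debenzylation under acid, where the catechol is not ionised, from 28 directly to 29. BCl3 with pentamethylbenzene as cation scavenger (CH2Cl2, −78 °C) should cleave all nine benzyl ethers.

## Further compounds

F1 | step 12 | 2-(benzyloxy)-1-bromo-4-iodobenzene | Brc1ccc(I)cc1OCc1ccccc1
F2 | step 12 | (S)-2-(benzyloxy)-1-[3-(benzyloxy)-4-bromophenyl]-5-(triisopropylsilyl)pent-4-yn-1-one | O=C([C@@H](OCc1ccccc1)CC#C[Si](C(C)C)(C(C)C)C(C)C)c1ccc(Br)c(OCc2ccccc2)c1
F3 | step 12 | (1R,2S)-2-(benzyloxy)-1-[3-(benzyloxy)-4-bromophenyl]-5-(triisopropylsilyl)pent-4-yn-1-ol | Brc1ccc([C@H]([C@@H](OCc2ccccc2)CC#C[Si](C(C)C)(C(C)C)C(C)C)O)cc1OCc1ccccc1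
F4 | step 12 | 5-(benzyloxy)-3-{[(1R,2S)-2-(benzyloxy)-1-[3-(benzyloxy)-4-bromophenyl]-5-(triisopropylsilyl)pent-4-yn-1-yl]oxy}pyridazine | Brc1ccc([C@H]([C@@H](OCc2ccccc2)CC#C[Si](C(C)C)(C(C)C)C(C)C)Oc2cc(OCc3ccccc3)cnn2)cc1OCc1ccccc1
F5 | step 12 | 5-(benzyloxy)-3-{[(1R,2S)-2-(benzyloxy)-1-[3-(benzyloxy)-4-bromophenyl]pent-4-yn-1-yl]oxy}pyridazine | Brc1ccc([C@H]([C@@H](OCc2ccccc2)CC#C)Oc2cc(OCc3ccccc3)cnn2)cc1OCc1ccccc1
F6 | step 12 | 5-(benzyloxy)-3-{[(1R,2S)-2-(benzyloxy)-1-[3-(benzyloxy)-4-bromophenyl]-5-(4,4,5,5-tetramethyl-1,3,2-dioxaborolan-2-yl)pent-4-yn-1-yl]oxy}pyridazine | Brc1ccc([C@H]([C@@H](OCc2ccccc2)CC#CB2OC(C)(C)C(C)(C)O2)Oc2cc(OCc3ccccc3)cnn2)cc1OCc1ccccc1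
F7 | step 12 | 2-{(2R,3S)-3,7-bis(benzyloxy)-2-[3-(benzyloxy)-4-bromophenyl]chroman-5-yl}-4,4,5,5-tetramethyl-1,3,2-dioxaborolane | Brc1ccc([C@H]2Oc3cc(OCc4ccccc4)cc(B4OC(C)(C)C(C)(C)O4)c3C[C@@H]2OCc2ccccc2)cc1OCc1ccccc1
F8 | step 12 | 2-{(2R,3S)-3,7-bis(benzyloxy)-2-[3-(benzyloxy)-4-(4,4,5,5-tetramethyl-1,3,2-dioxaborolan-2-yl)phenyl]chroman-5-yl}-4,4,5,5-tetramethyl-1,3,2-dioxaborolane | CC1(C)OB(c2ccc([C@H]3Oc4cc(OCc5ccccc5)cc(B5OC(C)(C)C(C)(C)O5)c4C[C@@H]3OCc3ccccc3)cc2OCc2ccccc2)OC1(C)C
F9 | step 9 | 5-(benzyloxy)-3-(methylsulfanyl)pyridazine | CSc1cc(OCc2ccccc2)cnn1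
F10 | step 9 | 5-(benzyloxy)-3-(methylsulfonyl)pyridazine | CS(=O)(=O)c1cc(OCc2ccccc2)cnn1
F11 | step 11 | 2-{(4S,5R)-4-(benzyloxy)-5-[3-(benzyloxy)-4-(methoxymethoxy)phenyl]-5-{[5-(benzyloxy)pyridazin-3-yl]oxy}pent-1-yn-1-yl}-2,3-dihydro-1H-naphtho[1,8-de][1,3,2]diazaborinine | COCOc1ccc([C@H]([C@@H](OCc2ccccc2)CC#CB2Nc3cccc4cccc(N2)c34)Oc2cc(OCc3ccccc3)cnn2)cc1OCc1ccccc1
F12 | step 11 | 2-{(2R,3S)-3,7-bis(benzyloxy)-2-[3-(benzyloxy)-4-(methoxymethoxy)phenyl]chroman-5-yl}-2,3-dihydro-1H-naphtho[1,8-de][1,3,2]diazaborinine | COCOc1ccc([C@H]2Oc3cc(OCc4ccccc4)cc(B4Nc5cccc6cccc(N4)c56)c3C[C@@H]2OCc2ccccc2)cc1OCc1ccccc1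
F13 | step 11 | {(2R,3S)-3,7-bis(benzyloxy)-2-[3-(benzyloxy)-4-hydroxyphenyl]chroman-5-yl}boronic acid | Oc1ccc([C@H]2Oc3cc(OCc4ccccc4)cc(B(O)O)c3C[C@@H]2OCc2ccccc2)cc1OCc1ccccc1
F14 | step 2 | methyl (S)-oxirane-2-carboxylate | COC(=O)[C@@H]1CO1
F15 | step 2 | methyl (S)-2-hydroxy-5-(triisopropylsilyl)pent-4-ynoate | COC(=O)[C@@H](O)CC#C[Si](C(C)C)(C(C)C)C(C)C
F16 | step 2 | methyl (S)-2-(benzyloxy)-5-(triisopropylsilyl)pent-4-ynoate | COC(=O)[C@@H](OCc1ccccc1)CC#C[Si](C(C)C)(C(C)C)C(C)C
F0 | step 16 | none | none
A1 | alternative 1 | (E)-1-[4-(benzyloxy)-2,6-bis(methoxymethoxy)phenyl]-3-[3-(benzyloxy)-4-(methoxymethoxy)phenyl]prop-2-en-1-one | COCOc1ccc(/C=C/C(=O)c2c(OCOC)cc(OCc3ccccc3)cc2OCOC)cc1OCc1ccccc1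
A2 | alternative 1 | [4-(benzyloxy)-2,6-bis(methoxymethoxy)phenyl]{(2R,3S)-3-[3-(benzyloxy)-4-(methoxymethoxy)phenyl]oxiran-2-yl}methanone | COCOc1ccc([C@@H]2O[C@H]2C(=O)c2c(OCOC)cc(OCc3ccccc3)cc2OCOC)cc1OCc1ccccc1
A3 | alternative 2 | 3-(benzyloxy)cyclobut-2-en-1-one | O=C1CC(OCc2ccccc2)=C1
A4 | alternative 2 | {3-[(4S,5S)-5-[3-(benzyloxy)-4-(methoxymethoxy)phenyl]-2,2-dimethyl-1,3-dioxolan-4-yl]prop-1-yn-1-yloxy}triisopropylsilane | CC(C)[Si](OC#CC[C@@H]1OC(C)(C)O[C@H]1c1ccc(OCOC)c(OCc2ccccc2)c1)(C(C)C)C(C)C
A5 | alternative 2 | 5-(benzyloxy)-2-{[(4S,5S)-5-[3-(benzyloxy)-4-(methoxymethoxy)phenyl]-2,2-dimethyl-1,3-dioxolan-4-yl]methyl}-3-(triisopropylsilyloxy)phenol | Oc1cc(OCc2ccccc2)cc(O[Si](C(C)C)(C(C)C)C(C)C)c1C[C@@H]1OC(C)(C)O[C@H]1c1ccc(OCOC)c(OCc2ccccc2)c1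
A6 | alternative 3 | 5-(benzyloxy)-2-(hydroxymethyl)-3-(methoxymethoxy)phenol | OCc1c(O)cc(OCc2ccccc2)cc1OCOC
A7 | alternative 3 | 2-{(E)-2-[3-(benzyloxy)-4-(methoxymethoxy)phenyl]ethenyl}-4,4,5,5-tetramethyl-1,3,2-dioxaborolane | COCOc1ccc(/C=C/B2OC(C)(C)C(C)(C)O2)cc1OCc1ccccc1
A8 | alternative 3 | 2-{(2S,3S)-7-(benzyloxy)-2-[3-(benzyloxy)-4-(methoxymethoxy)phenyl]-5-(methoxymethoxy)chroman-3-yl}-4,4,5,5-tetramethyl-1,3,2-dioxaborolane (2,3-trans) | COCOc1ccc([C@H]2Oc3cc(OCc4ccccc4)cc(OCOC)c3C[C@@H]2B2OC(C)(C)C(C)(C)O2)cc1OCc1ccccc1
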